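## Retrosynthetic overview

1. Target 27 ⇐ pyrone epoxy ketone 23 in one operation: methoxide opens the pyrone to a 3,5,7-triketo ester, Claisen closure builds the phloroglucinol ring A, and the new ortho-phenoxide opens the epoxide 6-endo to close ring C (C3 = retained epoxide carbon, C2 = inverted benzylic carbon); acid then removes the two MOM groups.
2. 23 ⇐ C-acylation of the dianion of triacetic acid lactone 20 with the (2R,3S)-epoxy N-acylpyrrole 19.
3. 19 ⇐ aldehyde 11 + ylide 17 by one-pot Wittig olefination / Sm–H8-BINOL nucleophilic epoxidation (both stereocentres are set here).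
4. 11 ⇐ resorcinol 1 by MOM protection and three successive directed ortho-metalations (geranyl, prenyl, CHO).
5. Ring order: ring B is bought (resorcinol); rings A and C are formed together in the last step, A first and C second.

Assumption: the Sm/H8-BINOL epoxidation is taken to follow the usual sense ((R)-ligand gives the (2S,3R)-epoxide), so the (S)-ligand is used; if a test run shows the opposite sense, the (R)-ligand is used instead.

Ar = 3-[(2E)-3,7-dimethylocta-2,6-dien-1-yl]-2,4-bis(methoxymethoxy)-5-(3-methylbut-2-en-1-yl)phenyl.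

## Route

Step 1
Reactants: 1 resorcinol
Product: 2 1,3-bis(methoxymethoxy)benzene
Conditions: NaH (2.5 equiv), MOMCl (2.4 equiv), DMF, 0 °C → rt
Reagents that add atoms: chloromethyl methyl ether (MOMCl), COCCl
Why: Williamson-type O-alkylation of both phenoxides (MOM protection), giving ethers that direct ortho-lithiation and survive BuLi, ylide, peroxide and methoxide.

Step 2
Reactants: 2 1,3-bis(methoxymethoxy)benzene; 3 geranyl bromide
Product: 5 2-[(2E)-3,7-dimethylocta-2,6-dien-1-yl]-1,3-bis(methoxymethoxy)benzene, via aryllithium 4 (not isolated)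
Conditions: n-BuLi (1.1 equiv), THF, 0 °C → rt, 1 h; CuBr·SMe2 (10 mol %), 3 (1.1 equiv), −78 °C → rt
Reagents that add atoms: geranyl bromide (3), CC(C)=CCC/C(C)=C/CBr
Why: Directed ortho-metalation removes the C2–H flanked by both OMOM groups, and the copper-assisted aryl nucleophile displaces the primary allylic bromide SN2 with the (E)-alkene retained.

Step 3
Reactants: 5 2-geranyl-1,3-bis(methoxymethoxy)benzene; 6 prenyl bromide
Product: 8 2-[(2E)-3,7-dimethylocta-2,6-dien-1-yl]-1,3-bis(methoxymethoxy)-4-(3-methylbut-2-en-1-yl)benzene, via aryllithium 7 (not isolated)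
Conditions: n-BuLi (1.2 equiv), TMEDA (1.2 equiv), THF, −20 → 0 °C, 1 h; CuBr·SMe2 (10 mol %), 6 (1.3 equiv), −78 °C → rt
Reagents that add atoms: prenyl bromide (6), CC(C)=CCBr
Why: Second directed ortho-metalation at C4 (C4 and C6 are equivalent in symmetric 5, and alkyllithium/TMEDA favours kinetic ring lithiation next to OMOM) followed by SN2 allylation.

Step 4
Reactants: 8 2-geranyl-1,3-bis(methoxymethoxy)-4-prenylbenzene
Product: 11 3-[(2E)-3,7-dimethylocta-2,6-dien-1-yl]-2,4-bis(methoxymethoxy)-5-(3-methylbut-2-en-1-yl)benzaldehyde, via aryllithium 9 (not isolated), via lithium hemiaminal alkoxide 10 (not isolated)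
Conditions: n-BuLi (1.3 equiv), TMEDA, THF, −20 → 0 °C; DMF (3 equiv), −78 → 0 °C; H2O
Reagents that add atoms: N,N-dimethylformamide, CN(C)C=O
Why: Third directed ortho-metalation at the only remaining position ortho to an OMOM group, then Bouveault formylation with DMF, the hemiaminal alkoxide collapsing to the aldehyde on aqueous quench.

Step 5
Reactants: 12 2-chloroacetamide; 13 2,5-dimethoxytetrahydrofuran
Product: 14 2-chloro-1-(1H-pyrrol-1-yl)ethan-1-one
Conditions: AcOH, 100 °C, 2 h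
Reagents that add atoms: 2,5-dimethoxytetrahydrofuran (13), COC1CCC(OC)O1
Why: Clauson–Kaas pyrrole synthesis, in which acid unmasks succinaldehyde from 13 and the primary amide nitrogen condenses with both carbonyls and aromatises to the N-acylpyrrole, leaving the C–Cl bond untouched.

Step 6
Reactants: 14 2-chloro-1-(1H-pyrrol-1-yl)ethan-1-one; 15 triphenylphosphine
Product: 17 1-(1H-pyrrol-1-yl)-2-(triphenyl-λ5-phosphanylidene)ethan-1-one, via phosphonium chloride 16 (not isolated)
Conditions: toluene, 80 °C; then 1 M aq NaOH, CH2Cl2, 0 °C, 10 min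
Reagents that add atoms: triphenylphosphine (15), c1ccc(cc1)P(c1ccccc1)c1ccccc1
Why: SN2 quaternisation of PPh3 by the α-chloro carbonyl compound and deprotonation of the acidic phosphonium salt give the bench-stable stabilised ylide.

Step 7
Reactants: 11 3-geranyl-2,4-bis(methoxymethoxy)-5-prenylbenzaldehyde; 17 1-(1H-pyrrol-1-yl)-2-(triphenyl-λ5-phosphanylidene)ethan-1-one
Product: 19 [(2R,3S)-3-Ar-oxiran-2-yl](1H-pyrrol-1-yl)methanone, via enoyl pyrrole 18 (not isolated)
Conditions: 17 (1.1 equiv), toluene, 90 °C; then Sm(O-iPr)3 (10 mol %), (S)-H8-BINOL (10 mol %), TBHP (1.5 equiv, in toluene), 4 Å MS, THF–toluene, rt; Et3N-deactivated silica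
Reagents that add atoms: ylide (17), O=C(C=P(c1ccccc1)(c1ccccc1)c1ccccc1)n1cccc1; tert-butyl hydroperoxide, CC(C)(C)OO
Why: Wittig olefination with the stabilised ylide gives the (E)-enoyl pyrrole, and the Sm–H8-BINOL/Ph3P=O-catalysed nucleophilic (Weitz–Scheffer-type) epoxidation delivers tert-butylperoxide to one face of the electron-poor alkene only, so the catalyst sets both epoxide carbons (2R,3S), the trans geometry follows from the (E)-alkene, and the prenyl and geranyl alkenes are not touched.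

Step 8
Reactants: 19 [(2R,3S)-3-Ar-oxiran-2-yl](1H-pyrrol-1-yl)methanone; 20 triacetic acid lactone (4-hydroxy-6-methyl-2H-pyran-2-one)
Product: 23 4-hydroxy-6-{2-[(2R,3S)-3-Ar-oxiran-2-yl]-2-oxoethyl}-2H-pyran-2-one, via dianion 21 (not isolated), via pyrrolyl carbinolate 22 (not isolated)
Conditions: 20 (2.0 equiv), LDA (4.1 equiv, commercial solution), THF–DMPU, −78 °C, 1 h; 19, −78 → 0 °C; AcOH, −78 °C; crude, no chromatography, used at once
Reagents that add atoms: triacetic acid lactone (20), CC1=CC(O)=CC(=O)O1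
Why: Claisen-type C-acylation of the lactone dianion at its 6-methyl carbon by the activated N-acylpyrrole, whose tetrahedral carbinolate prevents over-addition until it collapses on warming, while the epoxide stereocentres are not involved.

Step 9
Reactants: 23 4-hydroxy-6-{2-[(2R,3S)-3-Ar-oxiran-2-yl]-2-oxoethyl}-2H-pyran-2-one
Product: 27 (2R,3R)-2-{3-[(2E)-3,7-dimethylocta-2,6-dien-1-yl]-2,4-dihydroxy-5-(3-methylbut-2-en-1-yl)phenyl}-3,5,7-trihydroxy-2,3-dihydro-4H-chromen-4-one, via triketo ester 24 (not isolated), via epoxy ketone 25 (not isolated), via MOM-protected flavanonol 26 (not isolated)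
Conditions: Mg(OMe)2 (8 equiv), MeOH–THF, Ar (degassed), 55 °C; then HCl (to 2 M), MeOH, 45 °C
Reagents that add atoms: none
Why: Proposed new method: methoxide opens the pyrone of 23 to the Mg-chelated 3,5,7-triketo ester 24, whose C6 carbanion closes onto the ester carbonyl (biomimetic chalcone-synthase-type Claisen cyclisation; closest known reaction type is the Mg(OMe)2-mediated conversion of 6-(2-oxoalkyl)-4-hydroxy-2-pyrones and 3,5,7-triketo esters into acylphloroglucinols) to give ring A in 25, and an ortho-phenoxide then opens the Mg-activated epoxide 6-endo at the electron-rich benzylic carbon with inversion (closest known reaction type is the cyclisation of 2'-hydroxychalcone epoxides to trans-dihydroflavonols) to close ring C, so C3 (R) is the untouched epoxide α-carbon and C2 (R) the inverted β-carbon, the 2,3-trans isomer also being the thermodynamic one, after which HCl/MeOH transacetalises the two MOM ethers and cyclises any residual 25.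

## Compound list

1 | resorcinol | Oc1cccc(O)c1 | starting material
2 | 1,3-bis(methoxymethoxy)benzene | COCOc1cccc(OCOC)c1 | intermediate
3 | geranyl bromide, (2E)-1-bromo-3,7-dimethylocta-2,6-diene | CC(C)=CCC/C(C)=C/CBr | starting material
4 | 2,6-bis(methoxymethoxy)phenyllithium | COCOc1cccc(OCOC)c1[Li] | intermediate
5 | 2-[(2E)-3,7-dimethylocta-2,6-dien-1-yl]-1,3-bis(methoxymethoxy)benzene | CC(C)=CCC/C(C)=C/Cc1c(OCOC)cccc1OCOC | intermediate
6 | prenyl bromide, 1-bromo-3-methylbut-2-ene | CC(C)=CCBr | starting material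
7 | 3-[(2E)-3,7-dimethylocta-2,6-dien-1-yl]-2,4-bis(methoxymethoxy)phenyllithium | CC(C)=CCC/C(C)=C/Cc1c(OCOC)ccc([Li])c1OCOC | intermediate
8 | 2-[(2E)-3,7-dimethylocta-2,6-dien-1-yl]-1,3-bis(methoxymethoxy)-4-(3-methylbut-2-en-1-yl)benzene | CC(C)=CCC/C(C)=C/Cc1c(OCOC)ccc(CC=C(C)C)c1OCOC | intermediate
9 | 3-[(2E)-3,7-dimethylocta-2,6-dien-1-yl]-2,4-bis(methoxymethoxy)-5-(3-methylbut-2-en-1-yl)phenyllithium | CC(C)=CCC/C(C)=C/Cc1c(OCOC)c([Li])cc(CC=C(C)C)c1OCOC | intermediate
10 | lithium (dimethylamino)(Ar)methoxide, racemic at the hemiaminal carbon | CC(C)=CCC/C(C)=C/Cc1c(OCOC)c(C(O[Li])N(C)C)cc(CC=C(C)C)c1OCOC | intermediate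
11 | 3-[(2E)-3,7-dimethylocta-2,6-dien-1-yl]-2,4-bis(methoxymethoxy)-5-(3-methylbut-2-en-1-yl)benzaldehyde | CC(C)=CCC/C(C)=C/Cc1c(OCOC)c(C=O)cc(CC=C(C)C)c1OCOC | intermediate
12 | 2-chloroacetamide | NC(=O)CCl | starting material
13 | 2,5-dimethoxytetrahydrofuran (cis/trans mixture) | COC1CCC(OC)O1 | starting material
14 | 2-chloro-1-(1H-pyrrol-1-yl)ethan-1-one | O=C(CCl)n1cccc1 | intermediate
15 | triphenylphosphine | c1ccc(cc1)P(c1ccccc1)c1ccccc1 | starting material
16 | [2-oxo-2-(1H-pyrrol-1-yl)ethyl]triphenylphosphonium chloride | O=C(C[P+](c1ccccc1)(c1ccccc1)c1ccccc1)n1cccc1.[Cl-] | intermediate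
17 | 1-(1H-pyrrol-1-yl)-2-(triphenyl-λ5-phosphanylidene)ethan-1-one | O=C(C=P(c1ccccc1)(c1ccccc1)c1ccccc1)n1cccc1 | intermediate
18 | (2E)-3-Ar-1-(1H-pyrrol-1-yl)prop-2-en-1-one | CC(C)=CCC/C(C)=C/Cc1c(OCOC)c(/C=C/C(=O)n2cccc2)cc(CC=C(C)C)c1OCOC | intermediate
19 | [(2R,3S)-3-Ar-oxiran-2-yl](1H-pyrrol-1-yl)methanone (trans-epoxide) | CC(C)=CCC/C(C)=C/Cc1c(OCOC)c([C@@H]2O[C@H]2C(=O)n3cccc3)cc(CC=C(C)C)c1OCOC | intermediate
20 | triacetic acid lactone, 4-hydroxy-6-methyl-2H-pyran-2-one | CC1=CC(O)=CC(=O)O1 | starting material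
21 | dilithium dianion of 20 (lithiated at O-4 and at the 6-methyl carbon) | [Li]CC1=CC(O[Li])=CC(=O)O1 | intermediate
22 | dilithium pyrrolyl carbinolate, adduct of 21 to the carbonyl of 19 (epoxide as in 19, carbinol carbon as a mixture) | CC(C)=CCC/C(C)=C/Cc1c(OCOC)c([C@@H]2O[C@H]2C(O[Li])(CC3=CC(O[Li])=CC(=O)O3)n4cccc4)cc(CC=C(C)C)c1OCOC | intermediate
23 | 4-hydroxy-6-{2-[(2R,3S)-3-Ar-oxiran-2-yl]-2-oxoethyl}-2H-pyran-2-one | CC(C)=CCC/C(C)=C/Cc1c(OCOC)c([C@@H]2O[C@H]2C(=O)CC3=CC(O)=CC(=O)O3)cc(CC=C(C)C)c1OCOC | intermediate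
24 | methyl 7-[(2R,3S)-3-Ar-oxiran-2-yl]-3,5,7-trioxoheptanoate | CC(C)=CCC/C(C)=C/Cc1c(OCOC)c([C@@H]2O[C@H]2C(=O)CC(=O)CC(=O)CC(=O)OC)cc(CC=C(C)C)c1OCOC | intermediate
25 | [(2R,3S)-3-Ar-oxiran-2-yl](2,4,6-trihydroxyphenyl)methanone | CC(C)=CCC/C(C)=C/Cc1c(OCOC)c([C@@H]2O[C@H]2C(=O)c3c(O)cc(O)cc3O)cc(CC=C(C)C)c1OCOC | intermediate
26 | (2R,3R)-2-Ar-3,5,7-trihydroxy-2,3-dihydro-4H-chromen-4-one (2,3-trans, B-ring MOM ethers intact) | CC(C)=CCC/C(C)=C/Cc1c(OCOC)c(CC=C(C)C)cc([C@H]2Oc3cc(O)cc(O)c3C(=O)[C@@H]2O)c1OCOC | intermediate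
27 | (2R,3R)-2-{3-[(2E)-3,7-dimethylocta-2,6-dien-1-yl]-2,4-dihydroxy-5-(3-methylbut-2-en-1-yl)phenyl}-3,5,7-trihydroxy-2,3-dihydro-4H-chromen-4-one | CC(C)=CCC/C(C)=C/Cc1c(O)c(CC=C(C)C)cc([C@H]2Oc3cc(O)cc(O)c3C(=O)[C@@H]2O)c1O | target

## Step count and risks

Total steps: 9. Longest linear sequence: 7 (steps 1, 2, 3, 4, 7, 8, 9, from resorcinol); steps 5 and 6 make the ylide on a side branch.

The three steps most likely to fail:

**Step 9 (pyrone → ring A → ring C cascade).** The triketo ester may close by aldol instead of Claisen, or methanol may open the labile epoxide before ring A exists. The fallback sets out from 19 and comes back at 27, buying ring A instead of building it. Phloroglucinol is protected (NaH, MOMCl) as 1,3,5-tris(methoxymethoxy)benzene F1, which n-BuLi lithiates between two OMOM groups to 2,4,6-tris(methoxymethoxy)phenyllithium F2. F2 is acylated by 19 at −78 °C to give the epoxy ketone [(2R,3S)-3-Ar-oxiran-2-yl][2,4,6-tris(methoxymethoxy)phenyl]methanone F3. HCl in MeOH at 45 °C then removes all five MOM groups, and the freed ortho-phenol opens the epoxide at the benzylic carbon to give 27 directly as the trans isomer.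

**Step 8 (acylation of the lactone dianion).** The dianion is poorly soluble, and 23 carries an acidic pyrone OH next to an acid-labile epoxide. The fallback sets out from 19 and comes back at 24, replacing the pyrone by a neutral dioxinone as the triketide unit. 2,2,6-Trimethyl-4H-1,3-dioxin-4-one is acetylated at its methyl group (LiHMDS, then AcCl) to 2,2-dimethyl-6-(2-oxopropyl)-4H-1,3-dioxin-4-one F4. The dianion of F4 (LDA, 2 equiv) is acylated at its terminal methyl by 19 to give 6-{4-[(2R,3S)-3-Ar-oxiran-2-yl]-2,4-dioxobutyl}-2,2-dimethyl-4H-1,3-dioxin-4-one F5, which can be purified. Heating F5 in toluene–MeOH at 100 °C extrudes acetone to the acylketene 7-[(2R,3S)-3-Ar-oxiran-2-yl]-3,5,7-trioxohept-1-en-1-one F6, which methanol traps as the triketo ester 24. 24 is then taken through the Mg(OMe)2 and HCl stages of step 9.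

**Step 7 (one-pot Wittig / asymmetric epoxidation).** The electron-rich, ortho-substituted enoyl pyrrole may be too poor an acceptor for the Sm-bound peroxide, or the ee may be low. The fallback sets out from 11 and comes back at 23, using organocatalytic iminium activation and an aldol–oxidation sequence in place of steps 7 and 8. Wittig reaction of 11 with (triphenylphosphoranylidene)acetaldehyde gives (2E)-3-Ar-prop-2-enal F7. Epoxidation of F7 with aqueous H2O2 and the (R)-diarylprolinol trimethylsilyl ether catalyst (the enantiomer that gives the 2R,3S product) in CH2Cl2 gives (2R,3S)-3-Ar-oxirane-2-carbaldehyde F8; only the iminium-activated alkene reacts. Aldol addition of dianion 21 to F8 at −78 °C gives 4-hydroxy-6-{2-hydroxy-2-[3-Ar-oxiran-2-yl]ethyl}-2H-pyran-2-one F9 (epoxide carbons as in F8, both carbinol epimers). NaHCO3-buffered Dess–Martin periodinane oxidises F9 to 23.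

## Further compounds

F1 | step 9 | 1,3,5-tris(methoxymethoxy)benzene | COCOc1cc(OCOC)cc(OCOC)c1
F2 | step 9 | 2,4,6-tris(methoxymethoxy)phenyllithium | COCOc1cc(OCOC)c([Li])c(OCOC)c1
F3 | step 9 | [(2R,3S)-3-Ar-oxiran-2-yl][2,4,6-tris(methoxymethoxy)phenyl]methanone | CC(C)=CCC/C(C)=C/Cc1c(OCOC)c([C@@H]2O[C@H]2C(=O)c3c(OCOC)cc(OCOC)cc3OCOC)cc(CC=C(C)C)c1OCOC
F4 | step 8 | 2,2-dimethyl-6-(2-oxopropyl)-4H-1,3-dioxin-4-one | CC(=O)CC1=CC(=O)OC(C)(C)O1
F5 | step 8 | 6-{4-[(2R,3S)-3-Ar-oxiran-2-yl]-2,4-dioxobutyl}-2,2-dimethyl-4H-1,3-dioxin-4-one | CC(C)=CCC/C(C)=C/Cc1c(OCOC)c([C@@H]2O[C@H]2C(=O)CC(=O)CC3=CC(=O)OC(C)(C)O3)cc(CC=C(C)C)c1OCOC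
F6 | step 8 | 7-[(2R,3S)-3-Ar-oxiran-2-yl]-3,5,7-trioxohept-1-en-1-one (acylketene) | CC(C)=CCC/C(C)=C/Cc1c(OCOC)c([C@@H]2O[C@H]2C(=O)CC(=O)CC(=O)C=C=O)cc(CC=C(C)C)c1OCOC
F7 | step 7 | (2E)-3-Ar-prop-2-enal | CC(C)=CCC/C(C)=C/Cc1c(OCOC)c(/C=C/C=O)cc(CC=C(C)C)c1OCOC
F8 | step 7 | (2R,3S)-3-Ar-oxirane-2-carbaldehyde | CC(C)=CCC/C(C)=C/Cc1c(OCOC)c([C@@H]2O[C@H]2C=O)cc(CC=C(C)C)c1OCOC
F9 | step 7 | 4-hydroxy-6-{2-hydroxy-2-[3-Ar-oxiran-2-yl]ethyl}-2H-pyran-2-one, epoxide carbons as in F8, both carbinol epimers | CC(C)=CCC/C(C)=C/Cc1c(OCOC)c([C@@H]2O[C@H]2C(O)CC3=CC(O)=CC(=O)O3)cc(CC=C(C)C)c1OCOC
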